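**Plan**

- Numbering: acid chain C1 (CO2H) to C13 (on chroman C2); ring atoms O1, C2–C4, C4a, C5–C8, C8a.
- Retrosynthesis: (i) C7–C8 (alkenyl CH to allylic CH2) gives iodo-dienoate 5 and chromanyl diene 16; (ii) C8=C9 and the C9 oxygen lead back to the prenyl end of chroman 13; (iii) O1–C8a, then C4–C4a, lead back to (R)-linalool 10 and dihaloarene 9; (iv) in 5, C2=C3 (Wittig) and C6–CH3/C7–I (alkyne carbometalation).
- Enabling feature: C8/C9 can be the unsubstituted CH2=CH end of a 3-methyl-1,3-diene (C8=C9–C10(CH3)=C11) that 9-BBN hydroborates only at C8, and C7 is the iodine-bearing end of a 2-methylalk-1-enyl unit. Chroman C2 with its CH3, C3 and the C13–C10 arm is the carbinol carbon of linalool.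
- Forward: side arm 5 (3 steps); arene 9 (2 steps); 10 and 9 are joined at C4–C4a, the dihydropyran ring is closed at O1–C8a, the prenyl end is turned into the diene, the halves are joined at C7–C8, and both protecting groups are removed.
- Stereochemistry: C2 (R) comes from (R)-linalool and is never touched (ring closure is at the aryl carbon); 10E from E-selective allylic oxidation of the prenyl terminus; 6E from syn-carboalumination/iodinolysis; 2E from a stabilised ylide; the coupling retains geometry in both partners.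

Key step: step 10

Assumption: (R)-(−)-linalool of high enantiomeric purity and 2-bromo-1-iodo-3-methylbenzene are taken as catalogue compounds; the enantiomeric purity of the final acid is that of the linalool.

**Step 1**
Reactants: 1 pent-4-yn-1-ol
Product: 3 (4E)-5-iodo-4-methylpent-4-en-1-ol, via alkenylalane 2 (not isolated)
Conditions: Me3Al (3 equiv), Cp2ZrCl2 (0.25 equiv), CH2Cl2, 0 °C to rt; then I2 (1.2 equiv), THF, −30 to 0 °C; aq. Na2S2O3/Rochelle salt
Reagents that add atoms: trimethylaluminium, C[Al](C)C; iodine, II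
Why: Negishi zirconium-catalysed carboalumination adds CH3–Al syn across the terminal alkyne (methyl to the internal carbon, aluminium to the terminus, the hydroxyl carried as its aluminium alkoxide), and iodinolysis of the C–Al bond with retention should give the (E)-iodoalkene that becomes 6E of the target.

**Step 2**
Reactants: 3 (4E)-5-iodo-4-methylpent-4-en-1-ol
Product: 4 (4E)-5-iodo-4-methylpent-4-enal
Conditions: PhI(OAc)2 (1.1 equiv), TEMPO (10 mol %), CH2Cl2, rt
Reagents that add atoms: none
Why: TEMPO/PhI(OAc)2 oxidation of a primary alcohol stops at the aldehyde and leaves the alkenyl iodide untouched.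

**Step 3**
Reactants: 4 (4E)-5-iodo-4-methylpent-4-enal
Product: 5 ethyl (2E,6E)-7-iodo-2,6-dimethylhepta-2,6-dienoate
Conditions: Ph3P=C(CH3)CO2Et (1.2 equiv), CH2Cl2, rt to 40 °C
Reagents that add atoms: ethyl 2-(triphenyl-λ5-phosphanylidene)propanoate, CCOC(=O)C(C)=P(c1ccccc1)(c1ccccc1)c1ccccc1
Why: Wittig olefination with a stabilised α-methyl ylide should give the (E)-α-methyl enoate (2E of the target), and the alkenyl iodide is inert to the ylide.

**Step 4**
Reactants: 6 2-bromo-1-iodo-3-methylbenzene
Product: 8 4-bromo-3-iodo-5-methylphenol, via arylboronate 7 (not isolated)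
Conditions: B2pin2 (0.6 equiv), [Ir(OMe)(cod)]2 (1.5 mol %), dtbpy (3 mol %), THF, 60 °C; then Oxone (1.1 equiv), acetone/H2O, rt
Reagents that add atoms: potassium peroxymonosulfate (Oxone), [K+].OOS(=O)(=O)[O-]
Why: Iridium-catalysed C–H borylation is sterically controlled and should go to C5, the only C–H of the 1,2,3-trisubstituted ring without an ortho substituent (C–I and C–Br are tolerated), and Oxone oxidises the aryl boronate to the phenol in the same pot.

**Step 5**
Reactants: 8 4-bromo-3-iodo-5-methylphenol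
Product: 9 (4-bromo-3-iodo-5-methylphenoxy)tri(propan-2-yl)silane
Conditions: TIPSCl (1.2 equiv), imidazole (2.5 equiv), DMF, rt
Reagents that add atoms: chlorotri(propan-2-yl)silane, CC(C)[Si](Cl)(C(C)C)C(C)C
Why: Standard phenol silylation; the TIPS ether is chosen because it should survive the aqueous phosphate, carbonate and ylide bases of the later steps and is removed by fluoride.

**Step 6**
Reactants: 10 (R)-(−)-linalool, (3R)-3,7-dimethylocta-1,6-dien-3-ol; 9 (4-bromo-3-iodo-5-methylphenoxy)tri(propan-2-yl)silane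
Product: 12 (3R)-1-[2-bromo-3-methyl-5-(triisopropylsilyloxy)phenyl]-3,7-dimethyloct-6-en-3-ol, via alkylborane 11 (not isolated)
Conditions: 10 (1.3 equiv), 9-BBN (2.8 equiv), THF, 0 °C to rt; then 3 M aq. K3PO4, 9 (1.0 equiv), PdCl2(dppf)·CH2Cl2 (5 mol %), DMF, 45 °C
Reagents that add atoms: none
Why: 9-BBN hydroborates only the monosubstituted vinyl group of linalool (boron to the terminus, trisubstituted alkene untouched), and B-alkyl Suzuki–Miyaura coupling should occur at the C–I bond of 9, which undergoes oxidative addition far faster than the flanked C–Br bond; the carbinol stereocentre is not involved.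

**Step 7**
Reactants: 12 (3R)-1-[2-bromo-3-methyl-5-(triisopropylsilyloxy)phenyl]-3,7-dimethyloct-6-en-3-ol
Product: 13 {[(2R)-2,8-dimethyl-2-(4-methylpent-3-en-1-yl)-3,4-dihydro-2H-chromen-6-yl]oxy}tri(propan-2-yl)silane
Conditions: Pd(OAc)2 (5 mol %), 2-(di-tert-butylphosphino)-1,1'-binaphthyl (7 mol %), Cs2CO3 (1.5 equiv), toluene, 80 °C
Reagents that add atoms: none
Why: Palladium-catalysed intramolecular aryl etherification (Buchwald–Hartwig-type C–O coupling) closes the dihydropyran ring at O1–C8a through an aryl(alkoxo)palladium intermediate; the tertiary alkoxide has no hydrogen on the carbinol carbon for β-hydride elimination, and because the bond is made at the aryl carbon the C2 configuration is retained.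

**Step 8**
Reactants: 13 {[(2R)-2,8-dimethyl-2-(4-methylpent-3-en-1-yl)-3,4-dihydro-2H-chromen-6-yl]oxy}tri(propan-2-yl)silane
Product: 15 (2E)-5-[(2R)-2,8-dimethyl-6-(triisopropylsilyloxy)-3,4-dihydro-2H-chromen-2-yl]-2-methylpent-2-enal, via allylic alcohol 14 (not isolated)
Conditions: SeO2 (0.4 equiv), t-BuOOH (3 equiv, in decane), salicylic acid (10 mol %), CH2Cl2, rt; crude mixture, then MnO2 (15 equiv), CH2Cl2, rt
Reagents that add atoms: selenium dioxide (oxygen carrier), O=[Se]=O; tert-butyl hydroperoxide (stoichiometric oxygen source), CC(C)(C)OO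
Why: Riley allylic oxidation (ene reaction of SeO2 at the trisubstituted alkene, then [2,3]-sigmatropic shift of the allylseleninic acid) should deliver oxygen to the methyl group trans to the chain, which fixes 10E, and MnO2 oxidises only the allylic alcohol so that alcohol and aldehyde converge on the enal.

**Step 9**
Reactants: 15 (2E)-5-[(2R)-2,8-dimethyl-6-(triisopropylsilyloxy)-3,4-dihydro-2H-chromen-2-yl]-2-methylpent-2-enal
Product: 16 {[(2R)-2,8-dimethyl-2-[(3E)-4-methylhexa-3,5-dien-1-yl]-3,4-dihydro-2H-chromen-6-yl]oxy}tri(propan-2-yl)silane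
Conditions: Ph3PCH3Br (1.5 equiv), KOtBu (1.4 equiv), THF, 0 °C; then 15, 0 °C to rt
Reagents that add atoms: methyltriphenylphosphonium bromide, C[P+](c1ccccc1)(c1ccccc1)c1ccccc1.[Br-]
Why: Wittig methylenation of the enal with the non-stabilised ylide (the same reaction type that converts geranial into its 1,3,7-triene) forms the terminal C8=C9 double bond without touching the existing E-alkene.

**Step 10**
Reactants: 16 {[(2R)-2,8-dimethyl-2-[(3E)-4-methylhexa-3,5-dien-1-yl]-3,4-dihydro-2H-chromen-6-yl]oxy}tri(propan-2-yl)silane; 5 ethyl (2E,6E)-7-iodo-2,6-dimethylhepta-2,6-dienoate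
Product: 18 ethyl (2E,6E,10E)-13-[(2R)-2,8-dimethyl-6-(triisopropylsilyloxy)-3,4-dihydro-2H-chromen-2-yl]-2,6,10-trimethyltrideca-2,6,10-trienoate, via alkylborane 17 (not isolated)
Conditions: 9-BBN (1.15 equiv), THF, 0 °C to rt; then degassed 3 M aq. K3PO4 (3 equiv), 5 (1.0 equiv), PdCl2(dppf)·CH2Cl2 (5 mol %), Ph3As (10 mol %), DMF, rt, dark
Reagents that add atoms: none
Why: 9-BBN adds H–B syn and anti-Markovnikov across the monosubstituted C8=C9 vinyl end of the diene, placing boron on C8 and leaving the trisubstituted C10=C11 alkene untouched; after activation to the borate, Pd(0) inserts into the C7–I bond of 5 with retention, the primary alkyl group transmetalates, and reductive elimination forms the C7–C8 bond. The closest known reaction type is the B-alkyl Suzuki–Miyaura coupling of 9-BBN adducts with (E)-1-iodo-2-methylalkenes, and the hydroboration mirrors the known terminal-selective hydroboration of (E)-4,8-dimethylnona-1,3,7-triene on the way to homogeraniol. No ring is closed and no stereocentre is formed; C2 is remote and untouched, and both partners couple with retention, so 6E is carried over from 5 and 10E from 16. The step needs regio- and chemoselective hydroboration, which the steric demand of 9-BBN should secure (it discriminates the CH2= terminus from a trisubstituted alkene, and over-hydroboration is unlikely because the only alkene left in 17 is trisubstituted). It also needs chemoselective coupling beside the enoate, secured by adding 5 only after excess B–H has been destroyed with aqueous base and by using K3PO4 at room temperature, which should leave the ethyl ester and the aryl silyl ether intact. The wide bite angle of dppf with Ph3As as co-ligand favours reductive elimination over β-hydride elimination of the homoallylic alkylpalladium.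

**Step 11**
Reactants: 18 ethyl (2E,6E,10E)-13-[(2R)-2,8-dimethyl-6-(triisopropylsilyloxy)-3,4-dihydro-2H-chromen-2-yl]-2,6,10-trimethyltrideca-2,6,10-trienoate
Product: 20 garcinoic acid, (2E,6E,10E)-13-[(2R)-6-hydroxy-2,8-dimethyl-3,4-dihydro-2H-chromen-2-yl]-2,6,10-trimethyltrideca-2,6,10-trienoic acid, via phenol ester 19 (not isolated)
Conditions: TBAF (1.3 equiv), THF, 0 °C; then LiOH·H2O (5 equiv), MeOH/H2O (degassed), 40 °C, Ar; 1 M HCl to pH 3
Reagents that add atoms: lithium hydroxide, [Li+].[OH-]
Why: Fluoride cleaves the aryl silyl ether and hydroxide then saponifies the ethyl ester by acyl–oxygen cleavage, neither reagent touching the alkenes or C2; oxygen is excluded because the chromanol phenoxide is air-sensitive.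

**Compound list**

1 | pent-4-yn-1-ol | C#CCCCO | starting material
2 | dimethyl[(1E)-5-(dimethylalumanyloxy)-2-methylpent-1-en-1-yl]alumane | C/C(=C\[Al](C)C)CCCO[Al](C)C | intermediate
3 | (4E)-5-iodo-4-methylpent-4-en-1-ol | C/C(=C\I)CCCO | intermediate
4 | (4E)-5-iodo-4-methylpent-4-enal | C/C(=C\I)CCC=O | intermediate
5 | ethyl (2E,6E)-7-iodo-2,6-dimethylhepta-2,6-dienoate | C/C(=C\I)CC/C=C(\C)C(=O)OCC | intermediate
6 | 2-bromo-1-iodo-3-methylbenzene | Cc1cccc(I)c1Br | starting material
7 | 2-(4-bromo-3-iodo-5-methylphenyl)-4,4,5,5-tetramethyl-1,3,2-dioxaborolane | Cc1cc(B2OC(C)(C)C(C)(C)O2)cc(I)c1Br | intermediate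
8 | 4-bromo-3-iodo-5-methylphenol | Cc1cc(O)cc(I)c1Br | intermediate
9 | (4-bromo-3-iodo-5-methylphenoxy)tri(propan-2-yl)silane | Cc1cc(O[Si](C(C)C)(C(C)C)C(C)C)cc(I)c1Br | intermediate
10 | (R)-(−)-linalool, (3R)-3,7-dimethylocta-1,6-dien-3-ol | C=C[C@](C)(O)CCC=C(C)C | starting material
11 | 9-[(3S)-3-hydroxy-3,7-dimethyloct-6-en-1-yl]-9-borabicyclo[3.3.1]nonane (same spatial arrangement as 10; the descriptor changes by the CIP rules only) | C(C[C@](C)(O)CCC=C(C)C)B1C2CCCC1CCC2 | intermediate
12 | (3R)-1-[2-bromo-3-methyl-5-(triisopropylsilyloxy)phenyl]-3,7-dimethyloct-6-en-3-ol | Cc1cc(O[Si](C(C)C)(C(C)C)C(C)C)cc(CC[C@](C)(O)CCC=C(C)C)c1Br | intermediate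
13 | {[(2R)-2,8-dimethyl-2-(4-methylpent-3-en-1-yl)-3,4-dihydro-2H-chromen-6-yl]oxy}tri(propan-2-yl)silane | CC(C)=CCC[C@]1(C)CCc2cc(O[Si](C(C)C)(C(C)C)C(C)C)cc(C)c2O1 | intermediate
14 | (2E)-5-[(2R)-2,8-dimethyl-6-(triisopropylsilyloxy)-3,4-dihydro-2H-chromen-2-yl]-2-methylpent-2-en-1-ol | OC/C(C)=C/CC[C@]1(C)CCc2cc(O[Si](C(C)C)(C(C)C)C(C)C)cc(C)c2O1 | intermediate
15 | (2E)-5-[(2R)-2,8-dimethyl-6-(triisopropylsilyloxy)-3,4-dihydro-2H-chromen-2-yl]-2-methylpent-2-enal | O=C/C(C)=C/CC[C@]1(C)CCc2cc(O[Si](C(C)C)(C(C)C)C(C)C)cc(C)c2O1 | intermediate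
16 | {[(2R)-2,8-dimethyl-2-[(3E)-4-methylhexa-3,5-dien-1-yl]-3,4-dihydro-2H-chromen-6-yl]oxy}tri(propan-2-yl)silane | C=C/C(C)=C/CC[C@]1(C)CCc2cc(O[Si](C(C)C)(C(C)C)C(C)C)cc(C)c2O1 | intermediate
17 | 9-{(3E)-6-[(2R)-2,8-dimethyl-6-(triisopropylsilyloxy)-3,4-dihydro-2H-chromen-2-yl]-3-methylhex-3-en-1-yl}-9-borabicyclo[3.3.1]nonane | C(C/C(C)=C/CC[C@]1(C)CCc2cc(O[Si](C(C)C)(C(C)C)C(C)C)cc(C)c2O1)B3C4CCCC3CCC4 | intermediate
18 | ethyl (2E,6E,10E)-13-[(2R)-2,8-dimethyl-6-(triisopropylsilyloxy)-3,4-dihydro-2H-chromen-2-yl]-2,6,10-trimethyltrideca-2,6,10-trienoate | C/C(=C\CC/C(C)=C/CC[C@]1(C)CCc2cc(O[Si](C(C)C)(C(C)C)C(C)C)cc(C)c2O1)CC/C=C(\C)C(=O)OCC | intermediate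
19 | ethyl (2E,6E,10E)-13-[(2R)-6-hydroxy-2,8-dimethyl-3,4-dihydro-2H-chromen-2-yl]-2,6,10-trimethyltrideca-2,6,10-trienoate | C/C(=C\CC/C(C)=C/CC[C@]1(C)CCc2cc(O)cc(C)c2O1)CC/C=C(\C)C(=O)OCC | intermediate
20 | garcinoic acid, (2E,6E,10E)-13-[(2R)-6-hydroxy-2,8-dimethyl-3,4-dihydro-2H-chromen-2-yl]-2,6,10-trimethyltrideca-2,6,10-trienoic acid | C/C(=C\CC/C(C)=C/CC[C@]1(C)CCc2cc(O)cc(C)c2O1)CC/C=C(\C)C(=O)O | target

**Summary**

Total step count: 11. Longest linear sequence: 8 steps (steps 4 to 11, from 6).

**Steps most likely to fail**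

Step 10. The hydroboration may not stay confined to the C8 terminus, or the alkylborane may transmetalate so slowly that protodeboronation and β-hydride elimination take over and the coupling stalls. The fallback sets out from 16: it is hydroborated with 9-BBN as before but the borane is oxidised (NaBO3·4H2O, THF/H2O) to the homoallylic alcohol F1. This is converted into the homoallylic iodide F2 (I2, PPh3, imidazole, CH2Cl2, 0 °C), zinc is inserted (Zn dust, LiCl, THF, 40 °C) to give the alkylzinc iodide F3, and Negishi coupling with 5 (Pd(PPh3)4, THF, rt) comes back to the route at 18.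

Step 8. The allylic oxidation may stop at low conversion, over-oxidise, or attack the allylic C12 methylene or the benzylic C4 position, so that little enal is obtained. The fallback sets out from 13: the C10=C11 alkene is cleaved (OsO4 cat., NaIO4, 2,6-lutidine, dioxane/H2O) to the aldehyde F4, and the (E)-enal is rebuilt by Wittig reaction with 2-(triphenylphosphoranylidene)propanal (toluene, 80 °C), which comes back at 15.

Step 7. Oxidative addition at the electron-rich, doubly ortho-substituted C–Br bond and the C–O reductive elimination may both be slow, so that hydrodebromination dominates. The fallback sets out from 12: bromine is exchanged for iodine by copper-catalysed aromatic Finkelstein reaction (CuI, NaI, trans-N,N'-dimethylcyclohexane-1,2-diamine, dioxane, 110 °C) to give the aryl iodide F5. The ring is then closed by copper(I)-mediated Ullmann etherification (CuI, 3,4,7,8-tetramethyl-1,10-phenanthroline, Cs2CO3, toluene, 110 °C), which comes back at 13.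

**Further compounds**

F1 | step 10 | (3E)-6-[(2R)-2,8-dimethyl-6-(triisopropylsilyloxy)-3,4-dihydro-2H-chromen-2-yl]-3-methylhex-3-en-1-ol | OCC/C(C)=C/CC[C@]1(C)CCc2cc(O[Si](C(C)C)(C(C)C)C(C)C)cc(C)c2O1
F2 | step 10 | {[(2R)-2-[(3E)-6-iodo-4-methylhex-3-en-1-yl]-2,8-dimethyl-3,4-dihydro-2H-chromen-6-yl]oxy}tri(propan-2-yl)silane | ICC/C(C)=C/CC[C@]1(C)CCc2cc(O[Si](C(C)C)(C(C)C)C(C)C)cc(C)c2O1
F3 | step 10 | {(3E)-6-[(2R)-2,8-dimethyl-6-(triisopropylsilyloxy)-3,4-dihydro-2H-chromen-2-yl]-3-methylhex-3-en-1-yl}zinc iodide | I[Zn]CC/C(C)=C/CC[C@]1(C)CCc2cc(O[Si](C(C)C)(C(C)C)C(C)C)cc(C)c2O1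
F4 | step 8 | 3-[(2S)-2,8-dimethyl-6-(triisopropylsilyloxy)-3,4-dihydro-2H-chromen-2-yl]propanal (same spatial arrangement as 13; the descriptor changes by the CIP rules only) | O=CCC[C@]1(C)CCc2cc(O[Si](C(C)C)(C(C)C)C(C)C)cc(C)c2O1
F5 | step 7 | (3R)-1-[2-iodo-3-methyl-5-(triisopropylsilyloxy)phenyl]-3,7-dimethyloct-6-en-3-ol | Cc1cc(O[Si](C(C)C)(C(C)C)C(C)C)cc(CC[C@](C)(O)CCC=C(C)C)c1I
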